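**Retrosynthetic overview**

- The target comes from its 7,8-bis(triethylsilyl) ether, which arises in one base-triggered cycloisomerization of an acyclic ynone–methyl ketone. The carbocycle forms first (6-exo-dig Michael addition), the pyran second (oxa-6π electrocyclization of the resulting 2Z-dienone), and a final shift into conjugation sets C8a.
- The ynone comes from MnO2 oxidation of the Sonogashira product (C4a–C8a bond) of a 2-bromoallyl methyl ketone (C1, C5–C8a) and a side-chain pentenynol (C3, C4, C4a, C1'–C7').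
- The core fragment comes from the pivalaldehyde acetal of (R)-lactic acid: a self-regeneration-of-stereocentres aldol with 2-bromoacrolein sets C7 and C8, then Weinreb amide and MeMgBr.
- The side chain comes from L-isoleucine (C4', C5'): diazotization, methyl ketone, chelation-controlled alkynyl Grignard addition (C3'), LiAlH4 (E-alkene), acetal hydrolysis, ethynyl Grignard.
- C8a is not bought; it is set under thermodynamic control by C7 and C8 during the cycloisomerization.

Assumption: 2-bromoprop-2-enal and (R)-lactic acid are taken as commercial; locants C1–C8a and C1'–C7' are those of the target.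

**Route**

Step 1
Reactants: 1 L-isoleucine
Product: 2 (2S,3S)-2-hydroxy-3-methylpentanoic acid
Conditions: NaNO2, 1 M aq. H2SO4, 0 °C to rt
Reagents that add atoms: water, O
Why: Diazotization of the α-amino acid with hydrolysis through the α-lactone (double inversion) replaces NH2 by OH with net retention, so C4' and C5' are bought with isoleucine.

Step 2
Reactants: 2 (2S,3S)-2-hydroxy-3-methylpentanoic acid
Product: 3 (3S,4S)-3-hydroxy-4-methylhexan-2-one
Conditions: MeLi (3.3 equiv), Et2O, −78 to 0 °C; aq. HCl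
Reagents that add atoms: methyllithium, [Li]C
Why: Organolithium ketone synthesis from a carboxylic acid: the gem-dialkoxide formed from the lithium carboxylate collapses to the methyl ketone only on work-up, and the adjacent alkoxide keeps the carbinol stereocentre from enolizing.

Step 3
Reactants: 3 (3S,4S)-3-hydroxy-4-methylhexan-2-one; 4 3,3-diethoxyprop-1-yne
Product: 6 (4S,5S,6S)-1,1-diethoxy-4,6-dimethyloct-2-yne-4,5-diol, via alkynylmagnesium bromide 5 (not isolated)
Conditions: 4, EtMgBr, THF, 40 °C; then 3, −78 to 0 °C; aq. work-up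
Reagents that add atoms: none
Why: Cram-chelate-controlled Grignard addition: the magnesium alkoxide of the α-hydroxy ketone forms a five-membered chelate and the acetylide attacks the face anti to the sec-butyl group, setting the tertiary carbinol (C3') as S.

Step 4
Reactants: 6 (4S,5S,6S)-1,1-diethoxy-4,6-dimethyloct-2-yne-4,5-diol
Product: 7 (2E,4S,5S,6S)-1,1-diethoxy-4,6-dimethyloct-2-ene-4,5-diol
Conditions: LiAlH4, THF, 0 to 45 °C; aq. work-up
Reagents that add atoms: none
Why: Hydroxyl-directed trans-hydroalumination of the propargylic alcohol gives only the E-allylic alcohol, and the acetal is inert to LiAlH4.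

Step 5
Reactants: 7 (2E,4S,5S,6S)-1,1-diethoxy-4,6-dimethyloct-2-ene-4,5-diol
Product: 8 (2E,4S,5S,6S)-4,5-dihydroxy-4,6-dimethyloct-2-enal
Conditions: aq. citric acid, acetone, rt
Reagents that add atoms: water, O
Why: Mild acid-catalysed hydrolysis of the allylic acetal releases the E-enal, which cannot lactolize, without ionizing the tertiary allylic alcohol.

Step 6
Reactants: 8 (2E,4S,5S,6S)-4,5-dihydroxy-4,6-dimethyloct-2-enal
Product: 9 (4E,6S,7S,8S)-6,8-dimethyldec-4-en-1-yne-3,6,7-triol (both C3 epimers)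
Conditions: HC≡CMgBr (4 equiv), THF, −78 to 0 °C; aq. work-up
Reagents that add atoms: ethynylmagnesium bromide, C#C[Mg]Br
Why: 1,2-Grignard addition to the enal (the diol travels as its bis-alkoxide); the new carbinol is left as both epimers because step 13 oxidizes it to the C3 ketone.

Step 7
Reactants: 10 (R)-lactic acid; 11 pivalaldehyde
Product: 12 (2R,5R)-2-tert-butyl-5-methyl-1,3-dioxolan-4-one
Conditions: p-TsOH (cat.), H2SO4 (cat.), pentane, reflux (Dean–Stark); recrystallization from pentane, −78 °C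
Reagents that add atoms: none
Why: Acid-catalysed acetalization under thermodynamic control gives mainly the cis-dioxolanone (Seebach self-regeneration-of-stereocentres template), in which the lactate centre fixes the acetal carbon; crystallization gives the pure cis isomer.

Step 8
Reactants: 12 (2R,5R)-2-tert-butyl-5-methyl-1,3-dioxolan-4-one; 13 2-bromoprop-2-enal
Product: 16 (2R,5S)-5-[(1R)-2-bromo-1-(triethylsilyloxy)prop-2-en-1-yl]-2-tert-butyl-5-methyl-1,3-dioxolan-4-one, via lithium enolate 14 (not isolated), via lithium aldolate 15 (not isolated)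
Conditions: LiN(i-Pr)2, THF, −78 °C; 13, −78 °C; Et3SiOTf, −78 to −20 °C
Reagents that add atoms: triethylsilyl trifluoromethanesulfonate, CC[Si](CC)(CC)OS(=O)(=O)C(F)(F)F
Why: The aldol addition of the planar enolate occurs anti to the tert-butyl group (C7 set as S, retention relative to lactic acid) and through a Zimmerman–Traxler chair with the bromovinyl group equatorial (C8 set, dr about 4:1 expected, minor epimer removed by chromatography), and in-situ silylation of the aldolate blocks retro-aldol cleavage in step 9.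

Step 9
Reactants: 16 (2R,5S)-5-[(1R)-2-bromo-1-(triethylsilyloxy)prop-2-en-1-yl]-2-tert-butyl-5-methyl-1,3-dioxolan-4-one
Product: 17 (2S,3R)-4-bromo-2-hydroxy-N-methoxy-N,2-dimethyl-3-(triethylsilyloxy)pent-4-enamide
Conditions: MeNHOMe·HCl, i-PrMgCl, THF, −20 to 0 °C
Reagents that add atoms: N,O-dimethylhydroxylamine hydrochloride, CNOC.Cl
Why: Weinreb amide formation by aminolysis of the activated acylal carbonyl with the magnesium amide expels pivalaldehyde and frees the tertiary alcohol without touching either stereocentre.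

Step 10
Reactants: 17 (2S,3R)-4-bromo-2-hydroxy-N-methoxy-N,2-dimethyl-3-(triethylsilyloxy)pent-4-enamide
Product: 18 (2S,3R)-4-bromo-N-methoxy-N,2-dimethyl-2,3-bis(triethylsilyloxy)pent-4-enamide
Conditions: Et3SiOTf, 2,6-lutidine, CH2Cl2, −78 to 0 °C
Reagents that add atoms: triethylsilyl trifluoromethanesulfonate, CC[Si](CC)(CC)OS(=O)(=O)C(F)(F)F
Why: Silyl triflate silylation of the hindered tertiary alcohol, so that no alkoxide can add to the ynone in step 14; any 1,2-silyl migration in 17 converges on the same bis-silyl ether.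

Step 11
Reactants: 18 (2S,3R)-4-bromo-N-methoxy-N,2-dimethyl-2,3-bis(triethylsilyloxy)pent-4-enamide
Product: 19 (3S,4R)-5-bromo-3-methyl-3,4-bis(triethylsilyloxy)hex-5-en-2-one
Conditions: MeMgBr, THF, 0 °C to rt; aq. work-up
Reagents that add atoms: methylmagnesium bromide, C[Mg]Br
Why: Weinreb ketone synthesis: the chelated tetrahedral intermediate prevents over-addition and the vinyl bromide is inert to the Grignard reagent.

Step 12
Reactants: 19 (3S,4R)-5-bromo-3-methyl-3,4-bis(triethylsilyloxy)hex-5-en-2-one; 9 (4E,6S,7S,8S)-6,8-dimethyldec-4-en-1-yne-3,6,7-triol (both C3 epimers)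
Product: 20 (3S,4S,9E,11S,12S,13S)-8,11,12-trihydroxy-3,11,13-trimethyl-5-methylidene-3,4-bis(triethylsilyloxy)pentadec-9-en-6-yn-2-one (both C8 epimers)
Conditions: Pd(PPh3)4 (5 mol %), CuI (10 mol %), Et3N, THF, 45 °C
Reagents that add atoms: none
Why: Sonogashira coupling of the 2-bromoallyl silyl ether with the terminal alkyne forms the C4a–C8a bond and tolerates the free hydroxyls and the methyl ketone.

Step 13
Reactants: 20 (3S,4S,9E,11S,12S,13S)-8,11,12-trihydroxy-3,11,13-trimethyl-5-methylidene-3,4-bis(triethylsilyloxy)pentadec-9-en-6-yn-2-one (both C8 epimers)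
Product: 21 (3S,4S,9E,11S,12S,13S)-11,12-dihydroxy-3,11,13-trimethyl-5-methylidene-3,4-bis(triethylsilyloxy)pentadec-9-en-6-yne-2,8-dione
Conditions: MnO2 (20 equiv), CH2Cl2, rt
Reagents that add atoms: none
Why: MnO2 oxidizes only the doubly activated (allylic and propargylic) secondary alcohol, erasing the epimeric carbinol and giving the cross-conjugated ynone whose carbonyl oxygen becomes the pyran oxygen.

Step 14
Reactants: 21 (3S,4S,9E,11S,12S,13S)-11,12-dihydroxy-3,11,13-trimethyl-5-methylidene-3,4-bis(triethylsilyloxy)pentadec-9-en-6-yne-2,8-dione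
Product: 24 (7S,8S,8aS)-3-[(1E,3S,4S,5S)-3,4-dihydroxy-3,5-dimethylhept-1-en-1-yl]-7-methyl-7,8-bis(triethylsilyloxy)-1,7,8,8a-tetrahydro-6H-isochromen-6-one, via Z-dienone 22 (not isolated), via 2H-pyran 23 (not isolated)
Conditions: potassium tert-butoxide (0.3 equiv), THF (0.01 M), −20 °C to rt
Reagents that add atoms: none
Why: The methyl ketone enolate closes the carbocycle by 6-exo-dig Michael addition to the ynone, the resulting 2Z-dienone (a 1-oxatriene) closes the pyran by thermal disrotatory oxa-6π electrocyclization, and the base-mediated shift of the double bond into conjugation protonates C8a reversibly, so the more stable 8aS epimer results (H8 and H8a trans-diaxial, C8 silyloxy and C7 methyl equatorial).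

Step 15
Reactants: 24 (7S,8S,8aS)-3-[(1E,3S,4S,5S)-3,4-dihydroxy-3,5-dimethylhept-1-en-1-yl]-7-methyl-7,8-bis(triethylsilyloxy)-1,7,8,8a-tetrahydro-6H-isochromen-6-one
Product: 25 (7S,8S,8aS)-3-[(1E,3S,4S,5S)-3,4-dihydroxy-3,5-dimethylhept-1-en-1-yl]-7,8-dihydroxy-7-methyl-1,7,8,8a-tetrahydro-6H-isochromen-6-one
Conditions: HF·pyridine, pyridine, THF, 0 °C to rt
Reagents that add atoms: none
Why: Buffered fluoride desilylation removes both triethylsilyl ethers without generating alkoxides (no retro-aldol opening of the β-hydroxy ketone) and without strong acid (no ionization of the tertiary allylic alcohol).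

**Compound list**

1 | L-isoleucine | CC[C@H](C)[C@H](N)C(=O)O | starting material
2 | (2S,3S)-2-hydroxy-3-methylpentanoic acid | CC[C@H](C)[C@H](O)C(=O)O | intermediate
3 | (3S,4S)-3-hydroxy-4-methylhexan-2-one | CC[C@H](C)[C@H](O)C(C)=O | intermediate
4 | 3,3-diethoxyprop-1-yne | C#CC(OCC)OCC | starting material
5 | (3,3-diethoxyprop-1-yn-1-yl)magnesium bromide | CCOC(OCC)C#C[Mg]Br | intermediate
6 | (4S,5S,6S)-1,1-diethoxy-4,6-dimethyloct-2-yne-4,5-diol | CC[C@H](C)[C@H](O)[C@@](C)(O)C#CC(OCC)OCC | intermediate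
7 | (2E,4S,5S,6S)-1,1-diethoxy-4,6-dimethyloct-2-ene-4,5-diol | CC[C@H](C)[C@H](O)[C@@](C)(O)/C=C/C(OCC)OCC | intermediate
8 | (2E,4S,5S,6S)-4,5-dihydroxy-4,6-dimethyloct-2-enal | CC[C@H](C)[C@H](O)[C@@](C)(O)/C=C/C=O | intermediate
9 | (4E,6S,7S,8S)-6,8-dimethyldec-4-en-1-yne-3,6,7-triol (both C3 epimers) | CC[C@H](C)[C@H](O)[C@@](C)(O)/C=C/C(O)C#C | intermediate
10 | (R)-lactic acid | C[C@@H](O)C(=O)O | starting material
11 | pivalaldehyde (2,2-dimethylpropanal) | CC(C)(C)C=O | starting material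
12 | (2R,5R)-2-tert-butyl-5-methyl-1,3-dioxolan-4-one | C[C@H]1O[C@@H](C(C)(C)C)OC1=O | intermediate
13 | 2-bromoprop-2-enal | C=C(Br)C=O | starting material
14 | lithium (2R)-2-tert-butyl-5-methyl-1,3-dioxol-4-olate | [Li]OC1=C(C)O[C@@H](C(C)(C)C)O1 | intermediate
15 | lithium (1R)-2-bromo-1-[(2R,4S)-2-tert-butyl-4-methyl-5-oxo-1,3-dioxolan-4-yl]prop-2-en-1-olate | O=C1[C@@](C)(O[C@@H](C(C)(C)C)O1)[C@@H](O[Li])C(Br)=C | intermediate
16 | (2R,5S)-5-[(1R)-2-bromo-1-(triethylsilyloxy)prop-2-en-1-yl]-2-tert-butyl-5-methyl-1,3-dioxolan-4-one | O=C1[C@@](C)(O[C@@H](C(C)(C)C)O1)[C@@H](O[Si](CC)(CC)CC)C(Br)=C | intermediate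
17 | (2S,3R)-4-bromo-2-hydroxy-N-methoxy-N,2-dimethyl-3-(triethylsilyloxy)pent-4-enamide | CON(C)C(=O)[C@@](C)(O)[C@@H](O[Si](CC)(CC)CC)C(Br)=C | intermediate
18 | (2S,3R)-4-bromo-N-methoxy-N,2-dimethyl-2,3-bis(triethylsilyloxy)pent-4-enamide | CON(C)C(=O)[C@@](C)(O[Si](CC)(CC)CC)[C@@H](O[Si](CC)(CC)CC)C(Br)=C | intermediate
19 | (3S,4R)-5-bromo-3-methyl-3,4-bis(triethylsilyloxy)hex-5-en-2-one | CC(=O)[C@@](C)(O[Si](CC)(CC)CC)[C@@H](O[Si](CC)(CC)CC)C(Br)=C | intermediate
20 | (3S,4S,9E,11S,12S,13S)-8,11,12-trihydroxy-3,11,13-trimethyl-5-methylidene-3,4-bis(triethylsilyloxy)pentadec-9-en-6-yn-2-one (both C8 epimers) | CC[C@H](C)[C@H](O)[C@@](C)(O)/C=C/C(O)C#CC(=C)[C@H](O[Si](CC)(CC)CC)[C@](C)(O[Si](CC)(CC)CC)C(C)=O | intermediate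
21 | (3S,4S,9E,11S,12S,13S)-11,12-dihydroxy-3,11,13-trimethyl-5-methylidene-3,4-bis(triethylsilyloxy)pentadec-9-en-6-yne-2,8-dione | CC[C@H](C)[C@H](O)[C@@](C)(O)/C=C/C(=O)C#CC(=C)[C@H](O[Si](CC)(CC)CC)[C@](C)(O[Si](CC)(CC)CC)C(C)=O | intermediate
22 | (2S,3S,5Z)-5-[(3E,5S,6S,7S)-5,6-dihydroxy-5,7-dimethyl-2-oxonon-3-en-1-ylidene]-2-methyl-4-methylidene-2,3-bis(triethylsilyloxy)cyclohexan-1-one | CC[C@H](C)[C@H](O)[C@@](C)(O)/C=C/C(=O)/C=C1/CC(=O)[C@@](C)(O[Si](CC)(CC)CC)[C@@H](O[Si](CC)(CC)CC)C1=C | intermediate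
23 | (7S,8S)-3-[(1E,3S,4S,5S)-3,4-dihydroxy-3,5-dimethylhept-1-en-1-yl]-7-methyl-7,8-bis(triethylsilyloxy)-7,8-dihydro-1H-isochromen-6(5H)-one | CC[C@H](C)[C@H](O)[C@@](C)(O)/C=C/C1=CC2=C(CO1)[C@H](O[Si](CC)(CC)CC)[C@](C)(O[Si](CC)(CC)CC)C(=O)C2 | intermediate
24 | (7S,8S,8aS)-3-[(1E,3S,4S,5S)-3,4-dihydroxy-3,5-dimethylhept-1-en-1-yl]-7-methyl-7,8-bis(triethylsilyloxy)-1,7,8,8a-tetrahydro-6H-isochromen-6-one | CC[C@H](C)[C@H](O)[C@@](C)(O)/C=C/C1=CC2=CC(=O)[C@@](C)(O[Si](CC)(CC)CC)[C@@H](O[Si](CC)(CC)CC)[C@@H]2CO1 | intermediate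
25 | (7S,8S,8aS)-3-[(1E,3S,4S,5S)-3,4-dihydroxy-3,5-dimethylhept-1-en-1-yl]-7,8-dihydroxy-7-methyl-1,7,8,8a-tetrahydro-6H-isochromen-6-one | CC[C@H](C)[C@H](O)[C@@](C)(O)/C=C/C1=CC2=CC(=O)[C@@](C)(O)[C@@H](O)[C@@H]2CO1 | target

**Step count and risks**

Total step count: 15. Longest linear sequence: 10 steps (steps 1–6, then 12–15); the core branch (steps 7–11) joins at step 12.

The three steps most likely to fail:

Step 8 (aldol with 2-bromoprop-2-enal). The face anti to tert-butyl is reliable, but the carbinol (C8) selectivity of this enolate with aldehydes is only moderate and the enal is sensitive. The fallback sets out from 12. The aldol is quenched with aq. NH4Cl instead of the silyl triflate to give the carbinol epimers (2R,5S)-5-(2-bromo-1-hydroxyprop-2-en-1-yl)-2-tert-butyl-5-methyl-1,3-dioxolan-4-one F1. Dess–Martin periodinane converts both epimers into the single ketone (2R,5S)-5-(2-bromoprop-2-enoyl)-2-tert-butyl-5-methyl-1,3-dioxolan-4-one F2. Zn(BH4)2 reduces it 1,2 under chelation between the ketone and the ring oxygen on C5, with hydride entering from the methyl side, to (2R,5S)-5-[(1R)-2-bromo-1-hydroxyprop-2-en-1-yl]-2-tert-butyl-5-methyl-1,3-dioxolan-4-one F3. Silylation with Et3SiOTf and 2,6-lutidine comes back to the route at 16.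

Step 9 (opening of the very hindered acylal by the Weinreb magnesium amide). The carbonyl sits next to a fully substituted carbon and may react sluggishly. The fallback sets out from 16 and uses Me3SiCH2Li (3 equiv, THF, −78 °C). This gives the α-silyl ketone (3S,4R)-5-bromo-3-hydroxy-3-methyl-4-(triethylsilyloxy)-1-(trimethylsilyl)hex-5-en-2-one F4, held as its enolate so that no second addition occurs. Methanol removes the C-silyl group to give (3S,4R)-5-bromo-3-hydroxy-3-methyl-4-(triethylsilyloxy)hex-5-en-2-one F5. Et3SiOTf and 2,6-lutidine silylate the tertiary alcohol, and the fallback comes back at 19, bypassing 17 and 18.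

Step 14 (Michael / oxa-6π / conjugation cascade). The ynone may oligomerize, or the free side-chain hydroxyls may interfere before the methyl ketone enolate cyclizes. The fallback sets out from 21. Et3SiOTf and Et3N give the enol silane (3S,4S,9E,11S,12S,13S)-3,11,13-trimethyl-5-methylidene-2,3,4,11,12-pentakis(triethylsilyloxy)pentadeca-1,9-dien-6-yn-8-one F6, in which the side-chain hydroxyls are silylated as well. Me2AlCl (CH2Cl2, −78 °C) triggers an intramolecular Mukaiyama–Michael addition to the dienone (2S,3S,5Z)-5-[(3E,5S,6S,7S)-5,7-dimethyl-2-oxo-5,6-bis(triethylsilyloxy)non-3-en-1-ylidene]-2-methyl-4-methylidene-2,3-bis(triethylsilyloxy)cyclohexan-1-one F7. This closes by the same oxa-6π electrocyclization to (7S,8S)-3-[(1E,3S,4S,5S)-3,5-dimethyl-3,4-bis(triethylsilyloxy)hept-1-en-1-yl]-7-methyl-7,8-bis(triethylsilyloxy)-7,8-dihydro-1H-isochromen-6(5H)-one F8. DBU then moves the double bond into conjugation to give (7S,8S,8aS)-3-[(1E,3S,4S,5S)-3,5-dimethyl-3,4-bis(triethylsilyloxy)hept-1-en-1-yl]-7-methyl-7,8-bis(triethylsilyloxy)-1,7,8,8a-tetrahydro-6H-isochromen-6-one F9. HF·pyridine removes all four silyl groups, and the fallback comes back at 25.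

**Further compounds**

F1 | step 8 | (2R,5S)-5-(2-bromo-1-hydroxyprop-2-en-1-yl)-2-tert-butyl-5-methyl-1,3-dioxolan-4-one (carbinol epimers) | O=C1[C@@](C)(O[C@@H](C(C)(C)C)O1)C(O)C(Br)=C
F2 | step 8 | (2R,5S)-5-(2-bromoprop-2-enoyl)-2-tert-butyl-5-methyl-1,3-dioxolan-4-one | O=C1[C@@](C)(O[C@@H](C(C)(C)C)O1)C(=O)C(Br)=C
F3 | step 8 | (2R,5S)-5-[(1R)-2-bromo-1-hydroxyprop-2-en-1-yl]-2-tert-butyl-5-methyl-1,3-dioxolan-4-one | O=C1[C@@](C)(O[C@@H](C(C)(C)C)O1)[C@@H](O)C(Br)=C
F4 | step 9 | (3S,4R)-5-bromo-3-hydroxy-3-methyl-4-(triethylsilyloxy)-1-(trimethylsilyl)hex-5-en-2-one | C[Si](C)(C)CC(=O)[C@@](C)(O)[C@@H](O[Si](CC)(CC)CC)C(Br)=C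
F5 | step 9 | (3S,4R)-5-bromo-3-hydroxy-3-methyl-4-(triethylsilyloxy)hex-5-en-2-one | CC(=O)[C@@](C)(O)[C@@H](O[Si](CC)(CC)CC)C(Br)=C
F6 | step 14 | (3S,4S,9E,11S,12S,13S)-3,11,13-trimethyl-5-methylidene-2,3,4,11,12-pentakis(triethylsilyloxy)pentadeca-1,9-dien-6-yn-8-one | CC[C@H](C)[C@H](O[Si](CC)(CC)CC)[C@@](C)(O[Si](CC)(CC)CC)/C=C/C(=O)C#CC(=C)[C@H](O[Si](CC)(CC)CC)[C@](C)(O[Si](CC)(CC)CC)C(=C)O[Si](CC)(CC)CC
F7 | step 14 | (2S,3S,5Z)-5-[(3E,5S,6S,7S)-5,7-dimethyl-2-oxo-5,6-bis(triethylsilyloxy)non-3-en-1-ylidene]-2-methyl-4-methylidene-2,3-bis(triethylsilyloxy)cyclohexan-1-one | CC[C@H](C)[C@H](O[Si](CC)(CC)CC)[C@@](C)(O[Si](CC)(CC)CC)/C=C/C(=O)/C=C1/CC(=O)[C@@](C)(O[Si](CC)(CC)CC)[C@@H](O[Si](CC)(CC)CC)C1=C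
F8 | step 14 | (7S,8S)-3-[(1E,3S,4S,5S)-3,5-dimethyl-3,4-bis(triethylsilyloxy)hept-1-en-1-yl]-7-methyl-7,8-bis(triethylsilyloxy)-7,8-dihydro-1H-isochromen-6(5H)-one | CC[C@H](C)[C@H](O[Si](CC)(CC)CC)[C@@](C)(O[Si](CC)(CC)CC)/C=C/C1=CC2=C(CO1)[C@H](O[Si](CC)(CC)CC)[C@](C)(O[Si](CC)(CC)CC)C(=O)C2
F9 | step 14 | (7S,8S,8aS)-3-[(1E,3S,4S,5S)-3,5-dimethyl-3,4-bis(triethylsilyloxy)hept-1-en-1-yl]-7-methyl-7,8-bis(triethylsilyloxy)-1,7,8,8a-tetrahydro-6H-isochromen-6-one | CC[C@H](C)[C@H](O[Si](CC)(CC)CC)[C@@](C)(O[Si](CC)(CC)CC)/C=C/C1=CC2=CC(=O)[C@@](C)(O[Si](CC)(CC)CC)[C@@H](O[Si](CC)(CC)CC)[C@@H]2CO1
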